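Choose the next charge by asking, moment by moment, which of its two ways the substrate takes.

the same everywhere: time 2.5 min

| charge | substrate | reagent | remark |
|---|---|---|---|
| noon | 0.50 mM (fed, over 2.0 min) | 0.450 mM | all else is in the flask from the start; the feed brings no volume worth counting |
| summer | 0.50 mM | 0.450 mM (fed, over 30 s) | all else is in the flask from the start; the feed brings no volume worth counting |
| winter | 0.50 mM | 0.450 mM (fed, over 2.0 min) | all else is in the flask from the start; the feed brings no volume worth counting |
| dawn | 0.50 mM | 0.450 mM | everything together at the start |
| spring | 0.50 mM | 0.450 mM (in portions, 5, over 2.0 min) | first portion at the start, last at 2.0 min |

    substrate + reagent → target, rate k1*[substrate]^1.5*[reagent]^0.5 (k1 = 72 L mol⁻¹ s⁻¹)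
    crystals ⇌ target, rate k2*(cs2 - [target]) while solid is left; crystals form when [target] > cs2 (cs2 = 0.038 mM, k2 = 13 s⁻¹)
    substrate ⇌ dormant form (K3 = 2.8, k3 = 0.022 s⁻¹)

* the flask with the highest amount of target, in percent of the substrate charged ("all alike" if they lie within 1.5 percentage points) (noon / summer / winter / dawn / spring / all alike)
* final target, as a percentage of the substrate charged, in noon
* final target, as a percentage of the substrate charged, in summer
* final target, as a percentage of the substrate charged, in winter
* final target, as a percentage of the substrate charged, in dawn
* final target, as a percentage of the substrate charged, in spring

- amounts and yields of target count crystals too
- given per volume of solution although it is solid: crystals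
- run time (noon): 2.5 min

Substrate either reacts with reagent to give target or slides into the dormant form. With the charges of dawn, 1.55 is the value of the split, the rate constant of the reaction times the root of [substrate][reagent], over the forward constant of the slide, a selectivity factor for this moment. The reaction therefore leads at the start of dawn, and at that moment a share 60.8% of the substrate leaving goes to target. Reagent is the limiting reagent, and one for one its charge allows 90.0% of the substrate charged. My rough figure for dawn, ceiling times share, is 54.7%. It folds in neither the sinking of the split nor the return from the dormant form.

Each feed on this card lowers the split early, and the root weighs both species alike. At 15.0 s, counting what has entered and nothing consumed, the split is 1.10 in summer, 0.694 in spring, and 0.549 in both noon and winter, so this reckoning does not part those two. Dawn stands above them, so my choice for the next run is dawn, with everything charged together.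

The forecast also named dawn, giving 55% for dawn, 50.5% for summer, 43% for noon, 39% for spring and 37.5% for winter, since the race “favours having substrate and reagent both high from the start”.

The simulation gives dawn, with 54.5% in dawn, 48.2% in summer, 42.0% in noon, 38.7% in spring and 36.8% in winter.

Read at 1.25 min, the split is 0.396 in dawn and 0.427 in winter, yet at that reading target stands at 48.0% in dawn against 24.6% in winter, and the dormant form at 38.1% against 53.9%, so the two flasks parted before it. Taking the step to the dormant form away, both ways, narrows the difference in target between dawn and winter from 18 percentage points to 8.4 points. Winter with its reagent dosed over 0.200 min reaches 51.7%, still below dawn's 54.5%.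

(The constants are invented; the flask was simulated.)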